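Ring C (C8, C9, C11–C14) is disconnected into C8=C9 of ring B and a four-carbon ring: the contiguous C11(O)–C12(O)–C13(iPr)–C14(O) array is exactly the substitution pattern of a squaric-acid-derived cyclobutenone. Thermolysis of a 4-hydroxy-4-dienylcyclobutenone (4π ring opening, then 6π closure onto C8; Moore rearrangement) expands that four-membered ring by two atoms and delivers the fully substituted hydroquinone of ring C in one operation, with every substituent position fixed by the precursor. The precursor is an enantioenriched trans-fused ring A/B cyclohexadiene (C4, C5, C10 already set; C6=C7 retained for the later epoxidation–lactonization) bonded through C9 to the carbinol carbon of a 3-tert-butoxy-2-isopropylcyclobutenone.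

Key step: step 12

Assumption: the four starting materials are taken as purchasable. Names of bicyclic and tricyclic compounds use abietane numbering (ring A = C1–C5 and C10; ring B = C5–C10; ring C = C8, C9, C11–C14; C19 on C4, C20 on C10); β is the face of C20 and α the opposite face.

Step 1
Reactants: 1 tert-butyl 2-oxocyclohexane-1-carboxylate
Product: 3 tert-butyl 6-oxocyclohex-1-ene-1-carboxylate, via α-phenylselanyl keto ester 2 (not isolated)
Conditions: PhSeCl, pyridine, CH2Cl2, 0 °C; then 30% H2O2, 0 → 25 °C; used at once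
Reagents that add atoms: none
Why: α-Selenenylation of the β-keto ester and selenoxide syn-elimination can place the double bond only at C5=C10, because C5–H is the only β-hydrogen; no stereocenter is formed.

Step 2
Reactants: 3 tert-butyl 6-oxocyclohex-1-ene-1-carboxylate; 4 tert-butyl[(1-methoxyethenyl)oxy]dimethylsilane
Product: 6 tert-butyl (2S)-2-(2-methoxy-2-oxoethyl)-6-oxocyclohexane-1-carboxylate, via silyl enol ether 5 (not isolated)
Conditions: Cu(OTf)2 (10 mol %), t-Bu-box [2,2′-(propane-2,2-diyl)bis(4-tert-butyl-4,5-dihydro-1,3-oxazole)] (11 mol %), CH2Cl2, −78 °C; then dilute aq. HCl, THF, 0 °C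
Reagents that add atoms: none
Why: Enantioselective Mukaiyama–Michael addition in which the 1,3-dicarbonyl unit of 3 chelates the chiral Cu(OTf)2/bis(oxazoline) catalyst and the ketene silyl acetal attacks C5 on the face left open by the ligand (the ligand enantiomer that gives the 5S centre is used); C10 remains epimerizable, which is irrelevant for step 3.

Step 3
Reactants: 6 tert-butyl (2S)-2-(2-methoxy-2-oxoethyl)-6-oxocyclohexane-1-carboxylate; 7 1-chloro-3-iodopropane
Product: 8 tert-butyl (1R,2S)-1-(3-chloropropyl)-2-(2-methoxy-2-oxoethyl)-6-oxocyclohexane-1-carboxylate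
Conditions: Cs2CO3, DMF, 25 °C
Reagents that add atoms: none
Why: C-Alkylation of the β-keto ester enolate at the iodide end of 7; the C5 side chain sits pseudoaxial next to the planar enolate carbon and blocks one face, so the chloropropyl group enters anti to it and fixes C10 (C1 trans to C4, ester cis to C4), the relationship that later makes the ring fusion trans.

Step 4
Reactants: 8 tert-butyl (1R,2S)-1-(3-chloropropyl)-2-(2-methoxy-2-oxoethyl)-6-oxocyclohexane-1-carboxylate
Product: 9 tert-butyl (1R,6S)-1-(3-chloropropyl)-6-(2-methoxy-2-oxoethyl)-2-oxocyclohex-3-ene-1-carboxylate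
Conditions: 2-iodoxybenzoic acid (IBX, 1.3 equiv), DMSO, 70 °C
Reagents that add atoms: none
Why: IBX dehydrogenation of a ketone to the enone; only C8 carries enolizable hydrogens (C10 is quaternary), so the new double bond can only be C7=C8 and no stereocenter is touched.

Step 5
Reactants: 9 tert-butyl (1R,6S)-1-(3-chloropropyl)-6-(2-methoxy-2-oxoethyl)-2-oxocyclohex-3-ene-1-carboxylate
Product: 10 tert-butyl (1R,6R)-1-(3-chloropropyl)-6-(2-methoxy-2-oxoethyl)-2-(trifluoromethanesulfonyloxy)cyclohexa-2,4-diene-1-carboxylate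
Conditions: KN(SiMe3)2, THF, −78 °C; then PhNTf2, −78 → 0 °C
Reagents that add atoms: N-phenylbis(trifluoromethanesulfonimide), O=S(=O)(N(c1ccccc1)S(=O)(=O)C(F)(F)F)C(F)(F)F
Why: With no α′-hydrogen available the base removes the γ-hydrogen at C6 to give the linear dienolate, whose O-sulfonylation (enol triflate formation) gives the 2-triflyloxy-1,3-diene and masks the ketone for the enolate chemistry of step 6; C5 and C10 cannot epimerize.

Step 6
Reactants: 10 tert-butyl (1R,6R)-1-(3-chloropropyl)-6-(2-methoxy-2-oxoethyl)-2-(trifluoromethanesulfonyloxy)cyclohexa-2,4-diene-1-carboxylate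
Product: 12 ring A/B dienyl triflate diester (4α-CH3; 4β-CO2CH3; 5α-H; 10β-CO2t-Bu; C6=C7; C8=C9; 9-OTf), via ring-closed ester 11 (not isolated)
Conditions: LiN(i-Pr)2 (1.1 equiv), THF/DMPU, −78 → 0 °C; then −78 °C, LiN(i-Pr)2 (1.2 equiv); MeI, −78 → −20 °C
Reagents that add atoms: iodomethane, CI
Why: Intramolecular 6-exo-tet ester enolate alkylation closes ring A (the trans fusion is already fixed by C5 and C10), and the second enolate is methylated from the α face because the axial C10 tert-butoxycarbonyl group shields the β face in a 1,3-diaxial sense, which sets C4 with the ester carbon (C19) β.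

Step 7
Reactants: 12 ring A/B dienyl triflate diester
Product: 13 19-alcohol (4β-CH2OH; 4α-CH3; 10β-CO2t-Bu; 9-OTf diene)
Conditions: i-Bu2AlH (3 equiv), toluene, −78 → −20 °C; aq. KNaC4H4O6 (tartrate) work-up
Reagents that add atoms: none
Why: Hydride reduction of the methyl ester to the primary alcohol; the tert-butyl ester on quaternary C10 reacts much more slowly and the enol triflate is inert at low temperature.

Step 8
Reactants: 13 19-alcohol
Product: 14 19-O-tert-butyldiphenylsilyl ether of 13
Conditions: t-BuPh2SiCl, imidazole, DMF, 40 °C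
Reagents that add atoms: tert-butyl(chloro)diphenylsilane, CC(C)(C)[Si](Cl)(c1ccccc1)c1ccccc1
Why: Silylation under conditions that form no alkoxide (an alkoxide at C19 could lactonize onto the 1,3-diaxial C20 ester); the acid-stable silyl ether keeps O19 masked until the quinone stage.

Step 9
Reactants: 14 19-O-silyl dienyl triflate
Product: 15 9-trimethylstannyl diene (SnMe3 in place of OTf in 14)
Conditions: Pd(PPh3)4 (5 mol %), LiCl, Me3SnSnMe3, THF, 65 °C
Reagents that add atoms: hexamethylditin, C[Sn](C)(C)[Sn](C)(C)C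
Why: Pd(PPh3)4-catalysed stannylation of an enol triflate with a distannane (Stille-type coupling, LiCl assisting transmetalation) turns C9 into a latent nucleophile without touching the ester or silyl ether.

Step 10
Reactants: 16 3,4-di-tert-butoxycyclobut-3-ene-1,2-dione
Product: 18 3-tert-butoxy-4-(propan-2-yl)cyclobut-3-ene-1,2-dione, via carbinol adduct 17 (not isolated)
Conditions: i-PrMgCl, THF, −78 °C; then (CF3CO)2O, −78 → 0 °C; aq. NaHCO3
Reagents that add atoms: isopropylmagnesium chloride, CC(C)[Mg]Cl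
Why: 1,2-Addition to one squarate carbonyl, then trifluoroacetylation of the carbinol and ionization assisted by the vinylogous tert-butoxy group, which loses its tert-butyl cation, gives the 3-alkoxy-4-alkylcyclobutenedione (known squarate-to-cyclobutenedione transposition).

Step 11
Reactants: 15 9-trimethylstannyl diene; 18 3-tert-butoxy-4-(propan-2-yl)cyclobut-3-ene-1,2-dione
Product: 20 3-tert-butoxy-4-hydroxy-2-(propan-2-yl)cyclobut-2-en-1-one carrying the ring A/B dien-9-yl group at C4 (carbinol epimers), via dienyllithium 19 (not isolated)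
Conditions: MeLi (1.0 equiv), THF, −78 → −50 °C; then 18, −78 °C; aq. NH4Cl
Reagents that add atoms: none
Why: Tin–lithium exchange gives the dienyllithium, which adds 1,2 to the more electrophilic carbonyl of 18 (the one next to C–Ot-Bu; the other is a vinylogous ester) faster than to the hindered tert-butyl ester; the carbinol centre forms as a mixture, which is irrelevant because step 12 destroys it.

Step 12
Reactants: 20 4-hydroxy-4-dienylcyclobutenone
Product: 23 tricyclic arene (11,14-bis(methoxymethoxy); 12-Ot-Bu; 13-isopropyl; C6=C7; 10β-CO2t-Bu; 19-OSi(t-Bu)Ph2), via dienylketene 21 (not isolated), via hydroquinone 22 (not isolated)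
Conditions: toluene (degassed), 110 °C; then NaH, MeOCH2Cl, DMF, 0 → 25 °C (argon)
Reagents that add atoms: chloromethyl methyl ether, COCCl
Why: Heating opens the cyclobutenone by a conrotatory 4π-electrocyclic reaction in which the hydroxyl rotates outward, so the C9 dienyl group lies cis to the ketene in 21; the ketene carbon then bonds to C8 in a thermal disrotatory 6π-electrocyclization (the mode by which ring C is closed, new bond C8–C14), and enolization of the cyclohexadienone gives hydroquinone 22, which is O-alkylated in the same flask because it is air-sensitive. The closest known reaction type is the Moore rearrangement of 4-alkenyl-4-hydroxycyclobutenones to hydroquinones. No stereocenter is created: the carbinol centre of 20 and the transient sp3 C8 are erased on aromatization, and C4, C5 and C10 are not involved. The step needs regiocontrol of the ring C substituents and periselectivity: the first is fixed by the connectivity of 20 (carbinol carbon next to C–Ot-Bu, carbonyl next to C–iPr, hence O at C11, Ot-Bu at C12, iPr at C13, O at C14), the second by geometry, since only C8 of the ring-locked diene can reach the ketene carbon through a six-membered transition state, so C6=C7 survives as the styrene needed in step 13; keeping the temperature at 110 °C avoids a competing 1,5-hydrogen shift of the cyclohexadiene.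

Step 13
Reactants: 23 bis(methoxymethyl)-protected tricyclic arene
Product: 26 19-O-tert-butyldiphenylsilyl ether of the target (12-hydroxy-11,14-quinone; 7β,20-lactone; 6α-OH), via 6α,7α-epoxide 24 (not isolated), via benzenetriol lactone 25 (not isolated)
Conditions: dimethyldioxirane, acetone/CH2Cl2, −40 → 0 °C; then TFA/CH2Cl2 (1:4), 0 °C; then TFA/H2O (9:1), 25 °C; air, aq. NaHCO3 work-up
Reagents that add atoms: dimethyldioxirane, CC1(C)OO1
Why: Epoxidation of the C6=C7 styrene occurs on the α face because C19 and C20 shield the β face; acid opens the epoxide at benzylic C7 (cation stabilized by the ortho and para oxygens) and the carbonyl oxygen of the C10 tert-butyl ester, which can reach C7 only from the β face, closes the lactone with loss of isobutene (7β-O set, 6α-OH left), while the same acid removes both acetals and the aryl tert-butyl ether and air oxidizes the benzenetriol to the hydroxyquinone; O19 stays silylated so that no free hydroxyl can lactonize onto C20 while the C7–O bond is still ionizable.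

Step 14
Reactants: 26 19-O-silyl quinone lactone
Product: 27 target, (4S,5S,6R,7R,10R)-6α,12,19-trihydroxy-11,14-dioxoabieta-8,12-dien-20-oic acid 20,7β-lactone
Conditions: HF·pyridine, THF, 0 → 25 °C
Reagents that add atoms: none
Why: Fluoride cleavage of the silyl ether under mildly acidic conditions that generate no alkoxide, so the hindered lactone and the hydroxyquinone are left intact and no stereocenter is affected.

Compound list
1 | tert-butyl 2-oxocyclohexane-1-carboxylate | O=C1CCCCC1C(=O)OC(C)(C)C | starting material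
2 | tert-butyl 2-oxo-1-(phenylselanyl)cyclohexane-1-carboxylate | O=C1CCCCC1([Se]c1ccccc1)C(=O)OC(C)(C)C | intermediate
3 | tert-butyl 6-oxocyclohex-1-ene-1-carboxylate | O=C1CCCC=C1C(=O)OC(C)(C)C | intermediate
4 | tert-butyl[(1-methoxyethenyl)oxy]dimethylsilane | C=C(OC)O[Si](C)(C)C(C)(C)C | starting material
5 | tert-butyl (6S)-2-[(tert-butyldimethylsilyl)oxy]-6-(2-methoxy-2-oxoethyl)cyclohex-1-ene-1-carboxylate | CC(C)(C)[Si](C)(C)OC1=C(C(=O)OC(C)(C)C)[C@H](CC(=O)OC)CCC1 | intermediate
6 | tert-butyl (2S)-2-(2-methoxy-2-oxoethyl)-6-oxocyclohexane-1-carboxylate (C1 epimers and enol) | O=C1CCC[C@@H](CC(=O)OC)C1C(=O)OC(C)(C)C | intermediate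
7 | 1-chloro-3-iodopropane | ClCCCI | starting material
8 | tert-butyl (1R,2S)-1-(3-chloropropyl)-2-(2-methoxy-2-oxoethyl)-6-oxocyclohexane-1-carboxylate | O=C1CCC[C@@H](CC(=O)OC)[C@@]1(CCCCl)C(=O)OC(C)(C)C | intermediate
9 | tert-butyl (1R,6S)-1-(3-chloropropyl)-6-(2-methoxy-2-oxoethyl)-2-oxocyclohex-3-ene-1-carboxylate | O=C1C=CC[C@@H](CC(=O)OC)[C@@]1(CCCCl)C(=O)OC(C)(C)C | intermediate
10 | tert-butyl (1R,6R)-1-(3-chloropropyl)-6-(2-methoxy-2-oxoethyl)-2-(trifluoromethanesulfonyloxy)cyclohexa-2,4-diene-1-carboxylate | FC(F)(F)S(=O)(=O)OC1=CC=C[C@@H](CC(=O)OC)[C@@]1(CCCCl)C(=O)OC(C)(C)C | intermediate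
11 | ring-closed ester: ring A/B bicycle, 4-CO2CH3 (C4 epimers), 5α-H, 10β-CO2t-Bu, C6=C7, C8=C9, 9-OTf | COC(=O)C1CCC[C@@]2(C(=O)OC(C)(C)C)[C@H]1C=CC=C2OS(=O)(=O)C(F)(F)F | intermediate
12 | ring A/B dienyl triflate diester: 4α-CH3, 4β-CO2CH3, 5α-H, 10β-CO2t-Bu, C6=C7, C8=C9, 9-OTf | C[C@]1(C(=O)OC)CCC[C@@]2(C(=O)OC(C)(C)C)[C@H]1C=CC=C2OS(=O)(=O)C(F)(F)F | intermediate
13 | 19-alcohol: as 12 with 4β-CH2OH | C[C@]1(CO)CCC[C@@]2(C(=O)OC(C)(C)C)[C@H]1C=CC=C2OS(=O)(=O)C(F)(F)F | intermediate
14 | 19-O-tert-butyldiphenylsilyl ether of 13 | C[C@]1(CO[Si](c3ccccc3)(c3ccccc3)C(C)(C)C)CCC[C@@]2(C(=O)OC(C)(C)C)[C@H]1C=CC=C2OS(=O)(=O)C(F)(F)F | intermediate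
15 | 9-trimethylstannyl diene: as 14 with SnMe3 at C9 | C[C@]1(CO[Si](c3ccccc3)(c3ccccc3)C(C)(C)C)CCC[C@@]2(C(=O)OC(C)(C)C)[C@H]1C=CC=C2[Sn](C)(C)C | intermediate
16 | 3,4-di-tert-butoxycyclobut-3-ene-1,2-dione | CC(C)(C)OC1=C(OC(C)(C)C)C(=O)C1=O | starting material
17 | 2,3-di-tert-butoxy-4-hydroxy-4-(propan-2-yl)cyclobut-2-en-1-one (present as its magnesium alkoxide) | CC(C)C1(O)C(OC(C)(C)C)=C(OC(C)(C)C)C1=O | intermediate
18 | 3-tert-butoxy-4-(propan-2-yl)cyclobut-3-ene-1,2-dione | CC(C)C1=C(OC(C)(C)C)C(=O)C1=O | intermediate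
19 | C9 dienyllithium: as 15 with Li at C9 | C[C@]1(CO[Si](c3ccccc3)(c3ccccc3)C(C)(C)C)CCC[C@@]2(C(=O)OC(C)(C)C)[C@H]1C=CC=C2[Li] | intermediate
20 | 3-tert-butoxy-4-hydroxy-2-(propan-2-yl)cyclobut-2-en-1-one with the ring A/B dien-9-yl group at C4 (carbinol epimers) | C[C@]1(CO[Si](c3ccccc3)(c3ccccc3)C(C)(C)C)CCC[C@@]2(C(=O)OC(C)(C)C)[C@H]1C=CC=C2C1(O)C(OC(C)(C)C)=C(C(C)C)C1=O | intermediate
21 | dienylketene: C9–C(OH)=C(Ot-Bu)–C(iPr)=C=O, dienyl cis to the ketene arm | C[C@]1(CO[Si](c3ccccc3)(c3ccccc3)C(C)(C)C)CCC[C@@]2(C(=O)OC(C)(C)C)[C@H]1C=CC=C2/C(O)=C(\C(C(C)C)=C=O)OC(C)(C)C | intermediate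
22 | hydroquinone: 11,14-dihydroxy-12-tert-butoxy-13-isopropyl arene, C6=C7, 10β-CO2t-Bu, 19-OSi(t-Bu)Ph2 | C[C@]1(CO[Si](c3ccccc3)(c3ccccc3)C(C)(C)C)CCC[C@@]2(C(=O)OC(C)(C)C)[C@H]1C=Cc1c(O)c(C(C)C)c(OC(C)(C)C)c(O)c12 | intermediate
23 | 11,14-bis(methoxymethyl) ether of 22 | C[C@]1(CO[Si](c3ccccc3)(c3ccccc3)C(C)(C)C)CCC[C@@]2(C(=O)OC(C)(C)C)[C@H]1C=Cc1c(OCOC)c(C(C)C)c(OC(C)(C)C)c(OCOC)c12 | intermediate
24 | 6α,7α-epoxide of 23 | C[C@]1(CO[Si](c3ccccc3)(c3ccccc3)C(C)(C)C)CCC[C@@]2(C(=O)OC(C)(C)C)[C@H]1[C@H]3O[C@H]3c1c(OCOC)c(C(C)C)c(OC(C)(C)C)c(OCOC)c12 | intermediate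
25 | benzenetriol lactone: 11,12,14-trihydroxy arene, 7β,20-lactone, 6α-OH, 19-OSi(t-Bu)Ph2 | CC(C)c1c(O)c(O)c2c(c1O)[C@H]1OC(=O)[C@@]23CCC[C@](C)(CO[Si](c4ccccc4)(c4ccccc4)C(C)(C)C)[C@@H]3[C@H]1O | intermediate
26 | 19-O-tert-butyldiphenylsilyl ether of the target | CC(C)C1=C(O)C(=O)C2=C(C1=O)[C@H]1OC(=O)[C@@]23CCC[C@](C)(CO[Si](c4ccccc4)(c4ccccc4)C(C)(C)C)[C@@H]3[C@H]1O | intermediate
27 | (4S,5S,6R,7R,10R)-6α,12,19-trihydroxy-11,14-dioxoabieta-8,12-dien-20-oic acid 20,7β-lactone | CC(C)C1=C(O)C(=O)C2=C(C1=O)[C@H]1OC(=O)[C@@]23CCC[C@](C)(CO)[C@@H]3[C@H]1O | target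

Total step count: 14. Longest linear sequence: 13 (steps 1–9 and 11–14; step 10 is the side branch).

Steps most likely to fail

Step 13. After epoxidation the benzylic cation may undergo a 1,2-hydride shift to the C6 ketone instead of being captured by the ester, or the dioxirane may over-oxidize the electron-rich ring before it reaches the alkene. The fallback sets out from 23 and replaces the dioxirane by a dihydroxylation. OsO4 (catalytic) with N-methylmorpholine N-oxide in acetone/H2O should add from the α face to give the cis-6α,7α-diol F1. Treatment of F1 with TFA/CH2Cl2, then TFA/H2O under air, should ionize the benzylic 7-hydroxyl, close the lactone from the β face through the tert-butyl ester with inversion at C7, remove the acetals and the aryl tert-butyl ether, and give the quinone. The route is rejoined at 26.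

Step 2. Enantioselectivity may be low, or turnover slow, with the hindered tert-butyl ester acceptor. The fallback sets out from 3 and builds the C4–C19 unit from an allyl group.
- Cu(OTf)2/(R,R)-t-Bu-box-catalysed enantioselective Hosomi–Sakurai conjugate allylation with allyltrimethylsilane should give tert-butyl (2S)-6-oxo-2-(prop-2-en-1-yl)cyclohexane-1-carboxylate F2.
- Alkylation with 7 (Cs2CO3, DMF), as in step 3, should give the (1R,2S)-1-(3-chloropropyl) allyl keto ester F3.
- Ozonolysis (O3, CH2Cl2, −78 °C; Me2S) should give the aldehyde F4.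
- Pinnick oxidation (NaClO2, NaH2PO4, 2-methylbut-2-ene) should give the carboxylic acid F5.
- Esterification with Me3SiCHN2 in methanol/toluene rejoins the route at 8.

Step 11. Attack of methyllithium on the ester may compete with tin–lithium exchange, or the hindered dienyllithium may be protonated or decompose before it adds. The fallback sets out from 15 and uses an ester-tolerant magnesium reagent. Iododestannylation (iodine, CH2Cl2, 0 °C) should give the dienyl iodide F6. Iodine–magnesium exchange on F6 with i-PrMgCl·LiCl (THF, −40 °C) and addition of the dienylmagnesium reagent to 18 rejoins the route at 20.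

Further compounds
F1 | step 13 | cis-6α,7α-diol of 23 | C[C@]1(CO[Si](c3ccccc3)(c3ccccc3)C(C)(C)C)CCC[C@@]2(C(=O)OC(C)(C)C)[C@H]1[C@@H](O)[C@@H](O)c1c(OCOC)c(C(C)C)c(OC(C)(C)C)c(OCOC)c12
F2 | step 2 | tert-butyl (2S)-6-oxo-2-(prop-2-en-1-yl)cyclohexane-1-carboxylate | O=C1CCC[C@@H](CC=C)C1C(=O)OC(C)(C)C
F3 | step 2 | tert-butyl (1R,2S)-1-(3-chloropropyl)-6-oxo-2-(prop-2-en-1-yl)cyclohexane-1-carboxylate | O=C1CCC[C@@H](CC=C)[C@@]1(CCCCl)C(=O)OC(C)(C)C
F4 | step 2 | tert-butyl (1R,2S)-1-(3-chloropropyl)-6-oxo-2-(2-oxoethyl)cyclohexane-1-carboxylate | O=C1CCC[C@@H](CC=O)[C@@]1(CCCCl)C(=O)OC(C)(C)C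
F5 | step 2 | 2-[(1S,2R)-2-(tert-butoxycarbonyl)-2-(3-chloropropyl)-3-oxocyclohexyl]acetic acid | O=C1CCC[C@@H](CC(=O)O)[C@@]1(CCCCl)C(=O)OC(C)(C)C
F6 | step 11 | C9 dienyl iodide: as 15 with iodine at C9 | C[C@]1(CO[Si](c3ccccc3)(c3ccccc3)C(C)(C)C)CCC[C@@]2(C(=O)OC(C)(C)C)[C@H]1C=CC=C2I
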